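**Retrosynthetic overview**
- Target 18 comes from global hydrogenolysis: the CH2 bridge is carried as a diaryl CH–OH, ring A as a diphenylmethylene ketal, the ring B phenol as a benzyl ether, and the tertiary OH as an N,N-diisopropylcarbamate (removed by hydride just before).
- Key disconnection: the quaternary C–CH2 bond. An α-carbamoyloxy benzyllithium (a carbonyl-umpoled d1 carbanion) is alkylated with 1-iodo-4-methylpentane, with inversion, so an (S)-secondary carbamate gives the (S)-quaternary centre.
- Diaryl link: the ring B aryllithium (from ArBr) adds to ring A aldehyde 5 in the same flask, just before the key alkylation.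
- Ring B piece 10 comes from 4'-bromo-2'-hydroxyacetophenone (benzylation, asymmetric hydrogenation, carbamoylation); ring A piece 5 comes from 4-methylcatechol (ketal, ortho-lithiation/formylation).
- Rings: both benzene rings are bought. The only ring formed is the temporary 1,3-dioxole of the catechol ketal (step 1), opened in the last step.

Assumption: 1-iodo-4-methylpentane and the Ru precatalyst are bought; the ill-defined aluminium alkoxide aggregates of the LiAlH4 step are protonated on work-up and carry no number.

**Step 1**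
Reactants: 1 4-methylcatechol
Product: 2 5-methyl-2,2-diphenyl-1,3-benzodioxole
Conditions: Ph2CCl2 (1.1 equiv), neat, 170 °C, 30 min
Reagents that add atoms: dichlorodiphenylmethane ClC(Cl)(c1ccccc1)c1ccccc1
Why: Catechol ketal protection by double substitution at the gem-dichloride (HCl is driven off) gives a ketal with no acidic C–H that tolerates organolithiums and LiAlH4 and is later removed by hydrogenolysis.

**Step 2**
Reactants: 2 5-methyl-2,2-diphenyl-1,3-benzodioxole
Product: 5 6-methyl-2,2-diphenyl-1,3-benzodioxole-4-carbaldehyde, via aryllithium 3 (not isolated), via lithium hemiaminal alkoxide 4 (not isolated)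
Conditions: nBuLi (1.2 equiv), THF, −20 → 0 °C, 1 h; DMF (3 equiv), −78 °C → rt; H2O
Reagents that add atoms: N,N-dimethylformamide CN(C)C=O
Why: Directed ortho-metalation at the oxygen-flanked C–H remote from the methyl group (the other ortho site is buttressed by the methyl), then Bouveault formylation, puts the formyl carbon where the CH2 bridge of the target sits.

**Step 3**
Reactants: 6 1-(4-bromo-2-hydroxyphenyl)ethanone
Product: 7 1-[2-(benzyloxy)-4-bromophenyl]ethanone
Conditions: BnBr (1.2 equiv), K2CO3 (2 equiv), DMF, 60 °C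
Reagents that add atoms: benzyl bromide BrCc1ccccc1
Why: Williamson etherification of the phenoxide masks the phenol as a benzyl ether that survives organolithiums and hydride and falls in the final hydrogenolysis.

**Step 4**
Reactants: 7 1-[2-(benzyloxy)-4-bromophenyl]ethanone
Product: 8 (1S)-1-[2-(benzyloxy)-4-bromophenyl]ethanol
Conditions: H2 (8 atm), trans-RuCl2[(R)-xylbinap][(R)-daipen] (0.2 mol %), KOtBu (2 mol %), iPrOH, 25 °C
Reagents that add atoms: none
Why: Noyori asymmetric hydrogenation of an aryl methyl ketone (ortho-substituted ones included) through the outer-sphere Ru–H/N–H transition state gives the (S)-carbinol in high ee with the (R)/(R) precatalyst, leaves ArBr and OBn untouched, and sets the only stereocentre of the route.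

**Step 5**
Reactants: 8 (1S)-1-[2-(benzyloxy)-4-bromophenyl]ethanol
Product: 10 (1S)-1-[2-(benzyloxy)-4-bromophenyl]ethyl N,N-diisopropylcarbamate, via sodium alkoxide 9 (not isolated)
Conditions: NaH (1.3 equiv), THF, 0 °C → rt; iPr2NCOCl (1.3 equiv), reflux, 12 h
Reagents that add atoms: N,N-diisopropylcarbamoyl chloride CC(C)N(C(C)C)C(Cl)=O
Why: O-carbamoylation of the alkoxide breaks no bond at the stereocentre (S retained) and installs the hindered carbamate that directs and stabilises the α-lithiation of the next step.

**Step 6**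
Reactants: 10 (1S)-1-[2-(benzyloxy)-4-bromophenyl]ethyl N,N-diisopropylcarbamate, 5 6-methyl-2,2-diphenyl-1,3-benzodioxole-4-carbaldehyde, 11 1-iodo-4-methylpentane
Product: 16 (2S)-2-{2-(benzyloxy)-4-[hydroxy(6-methyl-2,2-diphenyl-1,3-benzodioxol-4-yl)methyl]phenyl}-6-methylheptan-2-yl N,N-diisopropylcarbamate (both carbinol epimers), via aryllithium 12 (not isolated), via lithium benzhydroxide 13 (not isolated), via dilithio carbamate 14 (not isolated), via lithium alkoxide 15 (not isolated)
Conditions: tBuLi (2.0 equiv), Et2O, −78 °C, 15 min; 5 (1.0 equiv), −78 °C, 30 min; sBuLi (1.3 equiv), −78 °C, 1 h; 11 (3 equiv), −78 °C, 6 h; H2O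
Reagents that add atoms: none
Why: Proposed new method: four organolithium events run in one flask, namely Br/Li exchange (the second tBuLi destroys tBuBr), 1,2-addition of aryllithium 12 to aldehyde 5 (the resulting O–Li makes the benzhydryl C–H non-acidic, so the link protects itself), carbamate-directed α-deprotonation by sBuLi with retention to the configurationally stable α-carbamoyloxy benzyllithium 14 (the ketone carbon made nucleophilic), and SE2 alkylation by the non-coordinating primary iodide anti to lithium, i.e. with inversion, which turns the (S)-secondary centre into the (S)-quaternary centre of the target; the closest known reaction type is the Hoppe-type lithiation and invertive alkylation of enantioenriched 1-arylethyl N,N-diisopropylcarbamates with alkyl halides, here preceded in the same flask by a halogen–lithium exchange/aldehyde addition.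

**Step 7**
Reactants: 16 (2S)-2-{2-(benzyloxy)-4-[hydroxy(6-methyl-2,2-diphenyl-1,3-benzodioxol-4-yl)methyl]phenyl}-6-methylheptan-2-yl N,N-diisopropylcarbamate
Product: 17 (2S)-2-{2-(benzyloxy)-4-[hydroxy(6-methyl-2,2-diphenyl-1,3-benzodioxol-4-yl)methyl]phenyl}-6-methylheptan-2-ol (both carbinol epimers)
Conditions: LiAlH4 (6 equiv), THF, reflux, 16 h; H2O work-up
Reagents that add atoms: none
Why: Reductive carbamate cleavage (hydride attacks the carbonyl, the tertiary alkoxide is expelled and the formamide is reduced on to the N-methylamine) frees the tertiary alcohol without breaking the C–O bond of the stereocentre, so the configuration is retained.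

**Step 8**
Reactants: 17 (2S)-2-{2-(benzyloxy)-4-[hydroxy(6-methyl-2,2-diphenyl-1,3-benzodioxol-4-yl)methyl]phenyl}-6-methylheptan-2-ol
Product: 18 Asperchondol A, 3-{3-hydroxy-4-[(2S)-2-hydroxy-6-methylheptan-2-yl]benzyl}-5-methylbenzene-1,2-diol
Conditions: H2 (1 atm), Pd(OH)2/C (20 wt %), EtOAc/EtOH 1:1, rt
Reagents that add atoms: none
Why: Global hydrogenolysis cleaves the benzyl ether, the diphenylmethylene ketal and the doubly benzylic secondary C–OH (activated by two aryl rings and the ortho-oxygen of ring A), whereas the hindered tertiary mono-benzylic alcohol is inert under neutral conditions, so the stereocentre is untouched.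

**Compound list**
1 | 4-methylcatechol (4-methylbenzene-1,2-diol) | Cc1ccc(O)c(O)c1 | starting material
2 | 5-methyl-2,2-diphenyl-1,3-benzodioxole | Cc1ccc2OC(c3ccccc3)(c3ccccc3)Oc2c1 | intermediate
3 | (6-methyl-2,2-diphenyl-1,3-benzodioxol-4-yl)lithium (formed in the flask) | Cc1cc([Li])c2OC(c3ccccc3)(c3ccccc3)Oc2c1 | intermediate
4 | lithium (dimethylamino)(6-methyl-2,2-diphenyl-1,3-benzodioxol-4-yl)methanolate, racemic (formed in the flask) | Cc1cc(C(O[Li])N(C)C)c2OC(c3ccccc3)(c3ccccc3)Oc2c1 | intermediate
5 | 6-methyl-2,2-diphenyl-1,3-benzodioxole-4-carbaldehyde | Cc1cc(C=O)c2OC(c3ccccc3)(c3ccccc3)Oc2c1 | intermediate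
6 | 1-(4-bromo-2-hydroxyphenyl)ethanone (4'-bromo-2'-hydroxyacetophenone) | CC(=O)c1ccc(Br)cc1O | starting material
7 | 1-[2-(benzyloxy)-4-bromophenyl]ethanone | CC(=O)c1ccc(Br)cc1OCc1ccccc1 | intermediate
8 | (1S)-1-[2-(benzyloxy)-4-bromophenyl]ethanol | C[C@H](O)c1ccc(Br)cc1OCc1ccccc1 | intermediate
9 | sodium (1S)-1-[2-(benzyloxy)-4-bromophenyl]ethanolate (formed in the flask) | C[C@H](O[Na])c1ccc(Br)cc1OCc1ccccc1 | intermediate
10 | (1S)-1-[2-(benzyloxy)-4-bromophenyl]ethyl N,N-diisopropylcarbamate | C[C@H](OC(=O)N(C(C)C)C(C)C)c1ccc(Br)cc1OCc1ccccc1 | intermediate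
11 | 1-iodo-4-methylpentane | CC(C)CCCI | starting material
12 | (1S)-1-[2-(benzyloxy)-4-lithiophenyl]ethyl N,N-diisopropylcarbamate (formed in the flask) | C[C@H](OC(=O)N(C(C)C)C(C)C)c1ccc([Li])cc1OCc1ccccc1 | intermediate
13 | lithium {3-(benzyloxy)-4-[(1S)-1-(diisopropylcarbamoyloxy)ethyl]phenyl}(6-methyl-2,2-diphenyl-1,3-benzodioxol-4-yl)methanolate, both carbinol epimers (formed in the flask) | C[C@H](OC(=O)N(C(C)C)C(C)C)c1ccc(C(O[Li])c2cc(C)cc3OC(c4ccccc4)(c4ccccc4)Oc23)cc1OCc1ccccc1 | intermediate
14 | C,O-dilithio species: 13 with lithium in place of the benzylic hydrogen at the carbamate-bearing carbon (retention, S) (formed in the flask) | C[C@]([Li])(OC(=O)N(C(C)C)C(C)C)c1ccc(C(O[Li])c2cc(C)cc3OC(c4ccccc4)(c4ccccc4)Oc23)cc1OCc1ccccc1 | intermediate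
15 | lithium alkoxide of 16 (O–Li at the diarylcarbinol, S at the quaternary carbon) (formed in the flask) | C[C@@](CCCC(C)C)(OC(=O)N(C(C)C)C(C)C)c1ccc(C(O[Li])c2cc(C)cc3OC(c4ccccc4)(c4ccccc4)Oc23)cc1OCc1ccccc1 | intermediate
16 | (2S)-2-{2-(benzyloxy)-4-[hydroxy(6-methyl-2,2-diphenyl-1,3-benzodioxol-4-yl)methyl]phenyl}-6-methylheptan-2-yl N,N-diisopropylcarbamate, both carbinol epimers | C[C@@](CCCC(C)C)(OC(=O)N(C(C)C)C(C)C)c1ccc(C(O)c2cc(C)cc3OC(c4ccccc4)(c4ccccc4)Oc23)cc1OCc1ccccc1 | intermediate
17 | (2S)-2-{2-(benzyloxy)-4-[hydroxy(6-methyl-2,2-diphenyl-1,3-benzodioxol-4-yl)methyl]phenyl}-6-methylheptan-2-ol, both carbinol epimers | C[C@@](CCCC(C)C)(O)c1ccc(C(O)c2cc(C)cc3OC(c4ccccc4)(c4ccccc4)Oc23)cc1OCc1ccccc1 | intermediate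
18 | Asperchondol A, 3-{3-hydroxy-4-[(2S)-2-hydroxy-6-methylheptan-2-yl]benzyl}-5-methylbenzene-1,2-diol | Cc1cc(O)c(O)c(Cc2ccc([C@@](C)(O)CCCC(C)C)c(O)c2)c1 | target

**Step count and risks**
Total steps: 8. Longest linear sequence: 6 steps (6 → 7 → 8 → 10 → 16 → 17 → 18); the ring A branch (1 → 2 → 5) joins in step 6.

Most likely to fail, step 6. Four organolithium operations share one flask, and residual tBuLi, LiBr and the alkoxide may disturb the α-lithiation. Fallback: reverse the polarity of the diaryl union and take it out of the key flask. Setting out from 10, Br/Li exchange to 12 as before is followed by DMF, which gives, through the lithium hemiaminal alkoxide F1, the isolated aldehyde (1S)-1-[2-(benzyloxy)-4-formylphenyl]ethyl N,N-diisopropylcarbamate F2 after aqueous work-up. In the key flask, ketal 2 is ortho-lithiated (nBuLi, TMEDA, Et2O, 0 °C) to aryllithium 3 and F2 is added at −78 °C. This gives lithium alkoxide 13 directly and free of LiBr; sBuLi and then 11 follow as in step 6, so the route is rejoined at 13 (aldehyde 5 is then not needed).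

Second, step 7. Hydride cleavage of a tertiary, very hindered N,N-diisopropylcarbamate may be slow or give elimination. Fallback: replace the alkyl iodide by a borane so that no carbamate remains in the product. 4-Methylpent-1-ene (3 equiv) and BH3·SMe2 in THF give tris(4-methylpentyl)borane F3. Setting out from 14, F3 (2.5 equiv; one equivalent is parked on the alkoxide) at −78 °C gives the lithium borate F4, since boranes, like alkyl halides, add anti to lithium (inversion). On warming, one 4-methylpentyl group migrates from boron to carbon with expulsion of the carbamate (inversion at carbon) to give the tertiary borane F5. NaOH/H2O2 oxidation (retention) then gives diol 17 directly, where the route is rejoined. The same fallback serves if the C-alkylation of step 6 loses enantiopurity.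

Third, step 8. The diarylcarbinol may resist hydrogenolysis, or forcing conditions may begin to cleave the tertiary benzylic alcohol. Fallback: activate only the secondary carbinol before reduction. Setting out from 17, Ac2O/pyridine/DMAP (cat.) at 0 °C acetylates the secondary diarylcarbinol and leaves the tertiary alcohol untouched, giving {3-(benzyloxy)-4-[(2S)-2-hydroxy-6-methylheptan-2-yl]phenyl}(6-methyl-2,2-diphenyl-1,3-benzodioxol-4-yl)methyl acetate F6. The doubly benzylic acetate is hydrogenolysed far more readily than an alcohol, so H2 (1 atm) over Pd/C in EtOAc at rt removes it together with the benzyl ether and the ketal, and the route is rejoined at 18.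

**Further compounds**
F1 | step 6 | lithium {3-(benzyloxy)-4-[(1S)-1-(diisopropylcarbamoyloxy)ethyl]phenyl}(dimethylamino)methanolate | C[C@H](OC(=O)N(C(C)C)C(C)C)c1ccc(C(O[Li])N(C)C)cc1OCc1ccccc1
F2 | step 6 | (1S)-1-[2-(benzyloxy)-4-formylphenyl]ethyl N,N-diisopropylcarbamate | C[C@H](OC(=O)N(C(C)C)C(C)C)c1ccc(C=O)cc1OCc1ccccc1
F3 | step 7 | tris(4-methylpentyl)borane | CC(C)CCCB(CCCC(C)C)CCCC(C)C
F4 | step 7 | lithium borate from 14 and F3 (boron on the carbamate-bearing carbon, R; O–Li at the diarylcarbinol) | C[C@@]([B-](CCCC(C)C)(CCCC(C)C)CCCC(C)C)(OC(=O)N(C(C)C)C(C)C)c1ccc(C(O[Li])c2cc(C)cc3OC(c4ccccc4)(c4ccccc4)Oc23)cc1OCc1ccccc1.[Li+]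
F5 | step 7 | tertiary borane after 1,2-migration: bis(4-methylpentyl)boryl group on C-2 (R) of the 2-aryl-6-methylheptane, O–Li at the diarylcarbinol | C[C@](B(CCCC(C)C)CCCC(C)C)(CCCC(C)C)c1ccc(C(O[Li])c2cc(C)cc3OC(c4ccccc4)(c4ccccc4)Oc23)cc1OCc1ccccc1
F6 | step 8 | {3-(benzyloxy)-4-[(2S)-2-hydroxy-6-methylheptan-2-yl]phenyl}(6-methyl-2,2-diphenyl-1,3-benzodioxol-4-yl)methyl acetate | C[C@@](CCCC(C)C)(O)c1ccc(C(OC(C)=O)c2cc(C)cc3OC(c4ccccc4)(c4ccccc4)Oc23)cc1OCc1ccccc1
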